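**Strategy.** The route rests on disconnecting the O1–C8a bond of the chromone. C8a of ring A lies para to the methoxy-bearing C6, and C5 and C7 both carry oxygen, so ring A can come from the symmetric dibenzyl ether of 2-methoxyresorcinol, acylated at its only activated position. In the key step the α-formyl deoxybenzoin, held as its chelated Z enol with all three phenols benzylated, loses two electrons and two protons while the enol oxygen bonds to the free ortho carbon of the aroyl ring. This closes the pyranone ring and fixes the 5,6,7-oxygenation pattern without regiochemical ambiguity. Hydrogenolysis and 4'-selective prenylation complete the synthesis.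

Key step: step 4

Remark on the chemistry: the formyl ketone is drawn as its hydrogen-bonded Z enol; its tautomers and rotamers interconvert, so the closure in step 4 does not depend on the geometry drawn. The target has no stereocentre.

**Step 1**
Reactants: 1 2-methoxybenzene-1,3-diol (2-methoxyresorcinol); 2 benzyl bromide (two equivalents are consumed)
Product: 3 1,3-bis(benzyloxy)-2-methoxybenzene
Conditions: BnBr (2.2 equiv), K2CO3 (3 equiv), DMF, 60 °C
Reagents that add atoms: benzyl bromide (second equivalent), BrCc1ccccc1
Why: A double Williamson ether synthesis in which each of the two phenoxides of the symmetric diol is alkylated by one equivalent of the reactive benzylic bromide, so only one dibenzyl ether can form.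

**Step 2**
Reactants: 3 1,3-bis(benzyloxy)-2-methoxybenzene; 4 2-[4-(benzyloxy)phenyl]acetic acid
Product: 6 1-[2,4-bis(benzyloxy)-3-methoxyphenyl]-2-[4-(benzyloxy)phenyl]ethan-1-one, via mixed trifluoroacetic anhydride 5 (not isolated)
Conditions: (CF3CO)2O, 85% H3PO4 (cat.), CH2Cl2, 0 °C to rt
Reagents that add atoms: none
Why: Friedel–Crafts acylation through the mixed anhydride; C4 and C6 of 3 are equivalent and each is ortho to one benzyloxy group and para to the other, whereas C5 is meta to both, so a single ketone should form under Brønsted-acid conditions mild enough to spare the benzyl ethers.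

**Step 3**
Reactants: 6 1-[2,4-bis(benzyloxy)-3-methoxyphenyl]-2-[4-(benzyloxy)phenyl]ethan-1-one
Product: 8 (Z)-1-[2,4-bis(benzyloxy)-3-methoxyphenyl]-2-[4-(benzyloxy)phenyl]-3-hydroxyprop-2-en-1-one, via sodium enolate 7 (not isolated)
Conditions: HCO2Et, NaH, THF, 0 °C to rt; then cold 1 M HCl
Reagents that add atoms: ethyl formate, CCOC=O
Why: Crossed Claisen condensation (α-formylation) of the acidic benzylic α-methylene with non-enolisable ethyl formate, driven by formation of the stabilised sodium enolate 7; acidification should give the chelated Z enol, which cannot close on its own because ring A has no free ortho hydroxyl.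

**Step 4**
Reactants: 8 (Z)-1-[2,4-bis(benzyloxy)-3-methoxyphenyl]-2-[4-(benzyloxy)phenyl]-3-hydroxyprop-2-en-1-one
Product: 9 5,7-bis(benzyloxy)-3-[4-(benzyloxy)phenyl]-6-methoxy-4H-chromen-4-one
Conditions: graphite anode, Pt cathode, undivided cell, constant current (about 2.2 F/mol), n-Bu4NPF6, 2,6-lutidine, HFIP/CH2Cl2, rt, Ar
Reagents that add atoms: none
Why: Proposed new method: the enolate formed with 2,6-lutidine is the most easily oxidised part of 8, so the anode should convert it into a delocalised 2-aryl-1,3-dicarbonyl radical whose formyl-derived oxygen adds to C8a, giving a cyclohexadienyl radical stabilised by the para methoxy group on C6 and by the C4 carbonyl; a second electron transfer and loss of the C8a proton restore the arene, and the protons are reduced to dihydrogen at the cathode. The closest known reaction types are the FeCl3-mediated oxidative O-arylation of α-aryl 1,3-dicarbonyl enols to benzofurans, the oxidative closure of 2-hydroxybenzophenones to xanthones (same O–C=C–C(=O)–aryl topology) and the anodic dehydrogenative lactonisation of biaryl-2-carboxylic acids. The pyranone ring closes in a six-membered mode by attack of oxygen on the ortho carbon of the aroyl ring (6-endo with respect to the C4a=C8a bond), and no stereocentre is created. The step needs site selectivity, which the substrate supplies: C8a is the only C–H of ring A within reach and lies para to a methoxy group, the five-membered closure onto C2' of ring B would hit a carbon meta to the 4'-benzyloxy group, and addition at the substituted ipso carbon C4a gives a crowded spiro radical that can reopen, whereas the C8a adduct aromatises irreversibly. It also needs oxygen rather than C3 to react and the oxidation to stop at the chromone: C3 is fully substituted and can only meet external partners, which weakly nucleophilic HFIP, exclusion of dioxygen and dilution disfavour, and product 9 has no enol and should be oxidised only at a clearly higher potential, so the charge is limited to about two faradays per mole. No Lewis acid is present, which keeps the benzyl ether ortho to the ketone in place and so shuts off the ordinary condensation through that oxygen to a 7-benzyloxy-8-methoxyisoflavone.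

**Step 5**
Reactants: 9 5,7-bis(benzyloxy)-3-[4-(benzyloxy)phenyl]-6-methoxy-4H-chromen-4-one
Product: 10 tectorigenin (5,7-dihydroxy-3-(4-hydroxyphenyl)-6-methoxy-4H-chromen-4-one)
Conditions: H2 (1 atm), 10% Pd/C, THF/MeOH, rt
Reagents that add atoms: none
Why: Catalytic hydrogenolysis of the three aryl benzyl ethers, which should be much faster than reduction of the C2=C3 bond of the vinylogous ester, so stopping after uptake of three equivalents of dihydrogen should leave the chromone and the methyl ether untouched.

**Step 6**
Reactants: 10 tectorigenin; 11 prenyl bromide (1-bromo-3-methylbut-2-ene)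
Product: 14 5,7-dihydroxy-6-methoxy-3-{4-[(3-methylbut-2-en-1-yl)oxy]phenyl}-4H-chromen-4-one, via dipotassium 7,4'-diphenoxide 12 (not isolated), via potassium 7-phenoxide 13 (not isolated)
Conditions: t-BuOK (2.05 equiv), DMF, 0 °C; prenyl bromide (1.0 equiv), 0 °C to rt; then 1 M HCl
Reagents that add atoms: none
Why: Williamson O-alkylation of the 7,4'-dianion, a known regioselective reaction of 7,4'-dihydroxyisoflavones: the 7-phenoxide is a vinylogous carboxylate delocalised into the C4 carbonyl and the 5-hydroxyl stays locked in its hydrogen bond, so the more basic 4'-phenoxide should take the single equivalent of the allylic bromide.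

**Compound list**
1 | 2-methoxybenzene-1,3-diol (2-methoxyresorcinol) | COc1c(O)cccc1O | starting material
2 | benzyl bromide | BrCc1ccccc1 | starting material
3 | 1,3-bis(benzyloxy)-2-methoxybenzene | COc1c(OCc2ccccc2)cccc1OCc1ccccc1 | intermediate
4 | 2-[4-(benzyloxy)phenyl]acetic acid | O=C(O)Cc1ccc(OCc2ccccc2)cc1 | starting material
5 | [4-(benzyloxy)phenyl]acetic trifluoroacetic anhydride | O=C(Cc1ccc(OCc2ccccc2)cc1)OC(=O)C(F)(F)F | intermediate
6 | 1-[2,4-bis(benzyloxy)-3-methoxyphenyl]-2-[4-(benzyloxy)phenyl]ethan-1-one | COc1c(OCc2ccccc2)ccc(C(=O)Cc2ccc(OCc3ccccc3)cc2)c1OCc1ccccc1 | intermediate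
7 | sodium (Z)-3-[2,4-bis(benzyloxy)-3-methoxyphenyl]-2-[4-(benzyloxy)phenyl]-3-oxoprop-1-en-1-olate | COc1c(OCc2ccccc2)ccc(C(=O)/C(=C\[O-])c2ccc(OCc3ccccc3)cc2)c1OCc1ccccc1.[Na+] | intermediate
8 | (Z)-1-[2,4-bis(benzyloxy)-3-methoxyphenyl]-2-[4-(benzyloxy)phenyl]-3-hydroxyprop-2-en-1-one | COc1c(OCc2ccccc2)ccc(C(=O)/C(=C\O)c2ccc(OCc3ccccc3)cc2)c1OCc1ccccc1 | intermediate
9 | 5,7-bis(benzyloxy)-3-[4-(benzyloxy)phenyl]-6-methoxy-4H-chromen-4-one | COc1c(OCc2ccccc2)cc2occ(-c3ccc(OCc4ccccc4)cc3)c(=O)c2c1OCc1ccccc1 | intermediate
10 | tectorigenin (5,7-dihydroxy-3-(4-hydroxyphenyl)-6-methoxy-4H-chromen-4-one) | COc1c(O)cc2occ(-c3ccc(O)cc3)c(=O)c2c1O | intermediate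
11 | prenyl bromide (1-bromo-3-methylbut-2-ene) | CC(C)=CCBr | starting material
12 | dipotassium 5-hydroxy-6-methoxy-4-oxo-3-(4-oxidophenyl)-4H-chromen-7-olate | COc1c([O-])cc2occ(-c3ccc([O-])cc3)c(=O)c2c1O.[K+].[K+] | intermediate
13 | potassium 5-hydroxy-6-methoxy-3-{4-[(3-methylbut-2-en-1-yl)oxy]phenyl}-4-oxo-4H-chromen-7-olate | COc1c([O-])cc2occ(-c3ccc(OCC=C(C)C)cc3)c(=O)c2c1O.[K+] | intermediate
14 | 5,7-dihydroxy-6-methoxy-3-{4-[(3-methylbut-2-en-1-yl)oxy]phenyl}-4H-chromen-4-one | COc1c(O)cc2occ(-c3ccc(OCC=C(C)C)cc3)c(=O)c2c1O | target

**Step count.** Total steps: 6. Longest linear sequence: 6 steps (1 to 14).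

**Steps most likely to fail**

Step 4 (proposed new method). The oxidised enol may be consumed at C3 (radical dimerisation, or capture by traces of water followed by deformylation) before its oxygen reaches C8a, which is activated only by the flanked methoxy group. It may also close at the ipso carbon C4a in a spiro mode with later loss of a benzyl group, or a benzyl ether may be cleaved oxidatively. The fallback uses known chemistry, sets out from ketone 6 and returns at isoflavone 9. A carbonyl-directed C–H borylation with an iridium catalyst ([Ir(OMe)(cod)]2, AsPh3, B2pin2, octane, 120 °C) would place boron on the single ring-A C–H ortho to the ketone and give the 6-pinacolboryl ketone F1. Oxidation (NaBO3·4H2O, THF/H2O, rt) would give the 6-hydroxy ketone F2. Heating with N,N-dimethylformamide dimethyl acetal (THF, 70 °C) would form the enaminone F3, which closes by attack of the new phenol on the enamine carbon with loss of dimethylamine to give 9. This is the classical deoxybenzoin ring closure with O1 installed before ring formation; only the new hydroxyl can cyclise because the other ortho oxygen is benzylated.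

Step 6. Alkylation may drift to the 7-oxygen or to C8, or go twice, if the dianion is incompletely formed or the two phenoxides react at similar rates. The fallback sets out from triol 10 and returns at 14. The monoanion (t-BuOK, 1.0 equiv, DMF, 0 °C), which resides on the most acidic 7-oxygen, would be acylated with pivaloyl chloride to the 7-pivalate F4. Its free 4'-phenol would be alkylated with prenyl bromide 11 (K2CO3, acetone, rt; the chelated 5-hydroxyl stays inert) to the 7-pivalate 4'-prenyl ether F5. Methanolysis (K2CO3, MeOH, rt) would remove the pivalate and give 14.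

Step 2. Acid-promoted loss of the benzyl group next to the new ketone, or self-acylation of the electron-rich arylacetic acid, may erode the acylation. The fallback sets out from ether 3 and acid 4 and returns at ketone 6. Bromination of 3 (NBS, MeCN, 0 °C) at the same activated position would give the aryl bromide F6. Acid 4 would be converted into its N-methoxy-N-methylamide F7 (MeNHOMe·HCl, EDC·HCl, Et3N, CH2Cl2). Bromine–lithium exchange of F6 (n-BuLi, THF, −78 °C) would give the aryllithium F8, whose addition to F7 and acidic work-up would deliver 6 without any electrophilic acylation.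

**Further compounds**
F1 | step 4 | 1-[2,4-bis(benzyloxy)-3-methoxy-6-(4,4,5,5-tetramethyl-1,3,2-dioxaborolan-2-yl)phenyl]-2-[4-(benzyloxy)phenyl]ethan-1-one | COc1c(OCc2ccccc2)cc(B2OC(C)(C)C(C)(C)O2)c(C(=O)Cc2ccc(OCc3ccccc3)cc2)c1OCc1ccccc1
F2 | step 4 | 1-[2,4-bis(benzyloxy)-6-hydroxy-3-methoxyphenyl]-2-[4-(benzyloxy)phenyl]ethan-1-one | COc1c(OCc2ccccc2)cc(O)c(C(=O)Cc2ccc(OCc3ccccc3)cc2)c1OCc1ccccc1
F3 | step 4 | (E)-1-[2,4-bis(benzyloxy)-6-hydroxy-3-methoxyphenyl]-2-[4-(benzyloxy)phenyl]-3-(dimethylamino)prop-2-en-1-one | COc1c(OCc2ccccc2)cc(O)c(C(=O)/C(=C/N(C)C)c2ccc(OCc3ccccc3)cc2)c1OCc1ccccc1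
F4 | step 6 | 5-hydroxy-3-(4-hydroxyphenyl)-6-methoxy-4-oxo-4H-chromen-7-yl 2,2-dimethylpropanoate | COc1c(OC(=O)C(C)(C)C)cc2occ(-c3ccc(O)cc3)c(=O)c2c1O
F5 | step 6 | 5-hydroxy-6-methoxy-3-{4-[(3-methylbut-2-en-1-yl)oxy]phenyl}-4-oxo-4H-chromen-7-yl 2,2-dimethylpropanoate | COc1c(OC(=O)C(C)(C)C)cc2occ(-c3ccc(OCC=C(C)C)cc3)c(=O)c2c1O
F6 | step 2 | 1,3-bis(benzyloxy)-4-bromo-2-methoxybenzene | COc1c(OCc2ccccc2)ccc(Br)c1OCc1ccccc1
F7 | step 2 | 2-[4-(benzyloxy)phenyl]-N-methoxy-N-methylacetamide | CON(C)C(=O)Cc1ccc(OCc2ccccc2)cc1
F8 | step 2 | [2,4-bis(benzyloxy)-3-methoxyphenyl]lithium | [Li]c1ccc(OCc2ccccc2)c(OC)c1OCc1ccccc1
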